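**Strategy.** Everything rests on an α-ketol ring expansion: in a 2-aryl-3-hydroxy-2,3-dihydrobenzofuran-3-carbaldehyde the O1-bearing benzylic carbon (future C2) shifts from the carbinol carbon (future C4) to the formyl carbon (future C3), turning the five-membered ring into the pyranone ring O1–C2–C3–C4–C4a–C8a. The step exploits the C4 ketone/C3 carbinol pair of that ring, conjugated to ring A. The hydroxy aldehyde arises in the same flask from a spiro-epoxy lactol, made by asymmetric epoxidation of an isoaurone, when its phenol opens the epoxide at the carbon bearing ring B. One operation thus forms O1–C2, fixes C2 and C3 and expands the ring; methylation and deprotection follow.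

Key step: step 8

Remark: ring A is carried as a symmetric 4-(benzyloxy)-3,5-dimethoxyphenyl unit, so the two positions ortho to the phenol are equivalent; the methyl ether that ends up peri to the C4 ketone is cleaved in the last step.

**Step 1**
Reactants: 1 4-(benzyloxy)-3,5-dimethoxybenzaldehyde
Product: 3 4-(benzyloxy)-3,5-dimethoxyphenol, via aryl formate 2 (not isolated)
Conditions: mCPBA, CH2Cl2, 0 °C → rt; then K2CO3 (cat.), MeOH, rt
Reagents that add atoms: mCPBA O=C(OO)c1cccc(Cl)c1
Why: Baeyer–Villiger (Dakin-type) oxidation of an electron-rich benzaldehyde, in which the trioxygenated aryl group migrates to give formate 2, which is methanolysed in the same flask.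

**Step 2**
Reactants: 3 4-(benzyloxy)-3,5-dimethoxyphenol; 4 glyoxylic acid (used as the monohydrate)
Product: 5 (RS)-2-[3-(benzyloxy)-6-hydroxy-2,4-dimethoxyphenyl]-2-hydroxyacetic acid
Conditions: aq. NaOH, 1,4-dioxane, 0 °C → rt; then HCl to pH 2
Reagents that add atoms: none
Why: ortho-hydroxyalkylation of the phenoxide by glyoxylate (Friedel–Crafts-type aldol); the para position is blocked and the two ortho positions are equivalent, so one regioisomer should form, and the racemic carbinol centre is removed in step 3.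

**Step 3**
Reactants: 5 (RS)-2-[3-(benzyloxy)-6-hydroxy-2,4-dimethoxyphenyl]-2-hydroxyacetic acid
Product: 6 5-(benzyloxy)-4,6-dimethoxybenzofuran-2(3H)-one
Conditions: Et3SiH (excess), TFA, CH2Cl2, 0 °C → rt
Reagents that add atoms: none
Why: ionic hydrogenation of the benzylic carbinol through the ortho-quinone-methide-type cation stabilised by the ring oxygens, followed by acid-catalysed lactonisation of the 2-hydroxyarylacetic acid.

**Step 4**
Reactants: 7 3-hydroxy-4,5-dimethoxybenzaldehyde
Product: 8 3-(benzyloxy)-4,5-dimethoxybenzaldehyde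
Conditions: BnBr, K2CO3, DMF, rt
Reagents that add atoms: benzyl bromide BrCc1ccccc1
Why: Williamson etherification of the only phenol.

**Step 5**
Reactants: 6 5-(benzyloxy)-4,6-dimethoxybenzofuran-2(3H)-one; 8 3-(benzyloxy)-4,5-dimethoxybenzaldehyde
Product: 9 (Z)-5-(benzyloxy)-3-[3-(benzyloxy)-4,5-dimethoxybenzylidene]-4,6-dimethoxybenzofuran-2(3H)-one
Conditions: Et3N (0.3 equiv), toluene, reflux, Dean–Stark; crystallisation
Reagents that add atoms: none
Why: Knoevenagel-type aldol condensation of the acidic lactone CH2 (its enolate is an aromatic 2-oxidobenzofuran); the (Z)-isomer, with ring B syn to the lactone carbonyl and away from the 4-methoxy group, should be the thermodynamic product and is taken on as a single isomer.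

**Step 6**
Reactants: 9 (Z)-5-(benzyloxy)-3-[3-(benzyloxy)-4,5-dimethoxybenzylidene]-4,6-dimethoxybenzofuran-2(3H)-one
Product: 10 (3S,3'S)-5-(benzyloxy)-3'-[3-(benzyloxy)-4,5-dimethoxyphenyl]-4,6-dimethoxy-2H-spiro[benzofuran-3,2'-oxiran]-2-one
Conditions: ent-Shi ketone of the enoate type (4,5-di-O-acetyl, 30 mol %), Oxone, NaHCO3, MeCN/aq. Na2EDTA, 0 °C
Reagents that add atoms: Oxone (potassium peroxymonosulfate) [K+].[O-]S(=O)(=O)OO
Why: Shi asymmetric epoxidation by a chiral dioxirane through a spiro transition state on a trans-stilbene-type trisubstituted alkene; the antipode of the D-fructose-derived catalyst (which gives R,R-epoxides from trans-stilbenes) should add oxygen syn to the face that sets both epoxide carbons as S.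

**Step 7**
Reactants: 10 (3S,3'S)-spiro-epoxy lactone
Product: 11 (3S,3'S)-5-(benzyloxy)-3'-[3-(benzyloxy)-4,5-dimethoxyphenyl]-4,6-dimethoxy-2H-spiro[benzofuran-3,2'-oxiran]-2-ol (anomeric mixture at C2)
Conditions: DIBAL-H (1.1 equiv), CH2Cl2, −78 °C; Rochelle salt
Reagents that add atoms: none
Why: partial reduction of the aryl lactone to the lactol through the tetrahedral aluminium hemiacetal, which is stable at −78 °C; the epoxide is untouched and the configuration of the new hemiacetal carbon is immaterial.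

**Step 8**
Reactants: 11 (3S,3'S)-spiro-epoxy lactol
Product: 14 (2R,3R)-6-(benzyloxy)-2-[3-(benzyloxy)-4,5-dimethoxyphenyl]-3-hydroxy-5,7-dimethoxychroman-4-one, via hydroxy epoxy aldehyde 12 (not isolated), via hydroxy aldehyde 13 (not isolated)
Conditions: Al(Ot-Bu)3 (1.2 equiv), toluene, 0 → 40 °C; aq. Rochelle salt
Reagents that add atoms: none
Why: Al(Ot-Bu)3 opens the lactol to the aluminium phenoxide of 12, whose phenoxide oxygen opens the epoxide at the benzylic carbon activated by ring B to give the chelated aluminium alkoxide of 13, and the O1–C2 carbon of this dihydrobenzofuran then shifts from the carbinol carbon to the aluminium-bound formyl carbon (α-ketol rearrangement). The closest known reaction types are the phenol opening of 2-(2-hydroxyaryl)oxiranes to 3-hydroxy-2,3-dihydrobenzofurans and the aluminium-alkoxide-mediated α-ketol ring expansion of 1-hydroxycycloalkanecarbaldehydes (D-homoannulation type). The transient dihydrofuran ring closes by 5-endo-tet epoxide opening, and the pyranone ring then closes by a suprafacial 1,2-alkyl shift that enlarges this ring from five to six members. C2 comes from the catalyst-set (S)-epoxide carbon by SN2 inversion and then migrates with retention, while C3 is set by the aluminium chelate (syn-periplanar O–C–C=O), in which C2 adds to the formyl face that places the new hydroxyl trans to the aryl group, which is also the thermodynamic arrangement. The step needs C2 rather than the ring-A carbon to migrate, which the developing conjugation of the new ketone with the trioxygenated ring A should favour, and an aryl shift would only give the 4-hydroxychroman-3-one, an α-ketol isomer that funnels to the same conjugated ketone 14. It also needs an SN2-type rather than an ionised epoxide opening, which the electron-withdrawing formyl group on the epoxide, the non-polar solvent and the weak Lewis acid should secure.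

**Step 9**
Reactants: 14 (2R,3R)-6-(benzyloxy)-2-[3-(benzyloxy)-4,5-dimethoxyphenyl]-3-hydroxy-5,7-dimethoxychroman-4-one
Product: 15 (2R,3R)-6-(benzyloxy)-2-[3-(benzyloxy)-4,5-dimethoxyphenyl]-3,5,7-trimethoxychroman-4-one
Conditions: Me3OBF4, 1,8-bis(dimethylamino)naphthalene, 4 Å MS, CH2Cl2, 0 °C → rt
Reagents that add atoms: trimethyloxonium tetrafluoroborate C[O+](C)C.F[B-](F)(F)F
Why: O-methylation of the secondary alcohol with Meerwein salt and a hindered non-nucleophilic base, which should not enolise the ketone, so C3 is not epimerised and the pyranone is not opened by retro-oxa-Michael reaction.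

**Step 10**
Reactants: 15 (2R,3R)-6-(benzyloxy)-2-[3-(benzyloxy)-4,5-dimethoxyphenyl]-3,5,7-trimethoxychroman-4-one
Product: 16 (2R,3R)-5,6-dihydroxy-2-(3-hydroxy-4,5-dimethoxyphenyl)-3,7-dimethoxychroman-4-one (target)
Conditions: BCl3 (excess), pentamethylbenzene, CH2Cl2, −78 → 0 °C; then MeOH, aq. NaHCO3
Reagents that add atoms: none
Why: BCl3 cleaves both benzyl ethers (the benzyl cation is trapped by pentamethylbenzene) and, through the six-membered boron chelate with the C4 carbonyl, should cleave only the peri 5-methyl ether among the methyl ethers.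

**Compound list**
1 | 4-(benzyloxy)-3,5-dimethoxybenzaldehyde | O=Cc1cc(OC)c(OCc2ccccc2)c(OC)c1 | starting material
2 | 4-(benzyloxy)-3,5-dimethoxyphenyl formate | O=COc1cc(OC)c(OCc2ccccc2)c(OC)c1 | intermediate (not isolated)
3 | 4-(benzyloxy)-3,5-dimethoxyphenol | Oc1cc(OC)c(OCc2ccccc2)c(OC)c1 | intermediate
4 | glyoxylic acid | O=CC(=O)O | starting material
5 | (RS)-2-[3-(benzyloxy)-6-hydroxy-2,4-dimethoxyphenyl]-2-hydroxyacetic acid | OC(C(=O)O)c1c(O)cc(OC)c(OCc2ccccc2)c1OC | intermediate
6 | 5-(benzyloxy)-4,6-dimethoxybenzofuran-2(3H)-one | O=C1Cc2c(OC)c(OCc3ccccc3)c(OC)cc2O1 | intermediate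
7 | 3-hydroxy-4,5-dimethoxybenzaldehyde | O=Cc1cc(O)c(OC)c(OC)c1 | starting material
8 | 3-(benzyloxy)-4,5-dimethoxybenzaldehyde | O=Cc1cc(OCc2ccccc2)c(OC)c(OC)c1 | intermediate
9 | (Z)-5-(benzyloxy)-3-[3-(benzyloxy)-4,5-dimethoxybenzylidene]-4,6-dimethoxybenzofuran-2(3H)-one | O=C1Oc2cc(OC)c(OCc3ccccc3)c(OC)c2/C1=C/c1cc(OCc2ccccc2)c(OC)c(OC)c1 | intermediate
10 | (3S,3'S)-5-(benzyloxy)-3'-[3-(benzyloxy)-4,5-dimethoxyphenyl]-4,6-dimethoxy-2H-spiro[benzofuran-3,2'-oxiran]-2-one | O=C1Oc2cc(OC)c(OCc3ccccc3)c(OC)c2[C@@]14O[C@H]4c1cc(OCc2ccccc2)c(OC)c(OC)c1 | intermediate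
11 | (3S,3'S)-5-(benzyloxy)-3'-[3-(benzyloxy)-4,5-dimethoxyphenyl]-4,6-dimethoxy-2H-spiro[benzofuran-3,2'-oxiran]-2-ol (anomeric mixture) | OC1Oc2cc(OC)c(OCc3ccccc3)c(OC)c2[C@@]14O[C@H]4c1cc(OCc2ccccc2)c(OC)c(OC)c1 | intermediate
12 | (2S,3S)-2-[3-(benzyloxy)-6-hydroxy-2,4-dimethoxyphenyl]-3-[3-(benzyloxy)-4,5-dimethoxyphenyl]oxirane-2-carbaldehyde | O=C[C@@]1(c2c(O)cc(OC)c(OCc3ccccc3)c2OC)O[C@H]1c1cc(OCc2ccccc2)c(OC)c(OC)c1 | intermediate (not isolated)
13 | (2R,3S)-5-(benzyloxy)-2-[3-(benzyloxy)-4,5-dimethoxyphenyl]-3-hydroxy-4,6-dimethoxy-2,3-dihydrobenzofuran-3-carbaldehyde | O=C[C@]1(O)c2c(OC)c(OCc3ccccc3)c(OC)cc2O[C@@H]1c1cc(OCc2ccccc2)c(OC)c(OC)c1 | intermediate (not isolated)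
14 | (2R,3R)-6-(benzyloxy)-2-[3-(benzyloxy)-4,5-dimethoxyphenyl]-3-hydroxy-5,7-dimethoxychroman-4-one | COc1cc2c(c(OC)c1OCc1ccccc1)C(=O)[C@H](O)[C@@H](c1cc(OCc3ccccc3)c(OC)c(OC)c1)O2 | intermediate
15 | (2R,3R)-6-(benzyloxy)-2-[3-(benzyloxy)-4,5-dimethoxyphenyl]-3,5,7-trimethoxychroman-4-one | COc1cc2c(c(OC)c1OCc1ccccc1)C(=O)[C@H](OC)[C@@H](c1cc(OCc3ccccc3)c(OC)c(OC)c1)O2 | intermediate
16 | (2R,3R)-5,6-dihydroxy-2-(3-hydroxy-4,5-dimethoxyphenyl)-3,7-dimethoxychroman-4-one | COc1cc2c(c(O)c1O)C(=O)[C@H](OC)[C@@H](c1cc(O)c(OC)c(OC)c1)O2 | target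

**Step count.** Total: 10 steps. Longest linear sequence: 9 steps (steps 1, 2, 3, 5, 6, 7, 8, 9, 10).

**Steps most likely to fail**

Step 8. The benzylic epoxide C–O bond may ionise before the phenoxide attacks, which would scramble C2 and allow a 1,2-shift to a β-keto aldehyde. The tertiary carbinol may also dehydrate to the aromatic benzofuran, or the ring-A carbon may migrate and the resulting chroman-3-one may enolise towards C2. Fallback, from 11 back to 14, separates the two events. The lactol 11 is treated with K2CO3 in MeCN at 0 °C so that the free phenoxide opens the epoxide by SN2, and the tertiary alkoxide is then capped with Et3SiOTf/2,6-lutidine to give the α-triethylsilyloxy aldehyde F1. An acyloin rearrangement of this α-silyloxy aldehyde under a bulky aluminium Lewis acid (methylaluminium bis(2,6-di-tert-butyl-4-methylphenoxide), toluene, −40 → 0 °C), with silyl transfer to the new C3 oxygen, should give the 3-triethylsilyloxy flavanone F2. HF·pyridine in THF then returns 14.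

Step 6. The dioxirane may show poor facial selectivity on this enoate-type alkene, and the aryl lactone may hydrolyse in the buffered aqueous medium. Fallback, from 9 back to the route at 13, uses an allylic-alcohol epoxidation. The lactone 9 is fully reduced (DIBAL-H, 3 equiv, CH2Cl2, −78 → 0 °C) to the (Z)-allylic alcohol F3. Sharpless asymmetric epoxidation with D-(−)-diethyl tartrate (stoichiometric Ti(OiPr)4, TBHP, 4 Å MS, CH2Cl2, −20 °C) should give the (2R,3S)-epoxy alcohol F4. Its phenol opens the epoxide at the benzylic carbon with inversion (on titanium, or on brief K2CO3 treatment) to the dihydrobenzofuran diol F5. Oxidation of the primary alcohol (TEMPO, PhI(OAc)2, CH2Cl2) gives 13, which is taken directly into the Al(Ot-Bu)3 conditions of step 8 to reach 14.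

Step 10. Once the boron phenoxides have formed, a second methyl ether (the flanked 4'-methoxy or the chelated 3-methoxy group) may be cleaved, or the peri ether may be cleaved incompletely. Fallback, from 15 back to 16, splits the deprotection. Hydrogenolysis (H2, Pd/C, EtOAc, rt) removes both benzyl groups to give the 5-O-methyl diphenol F6. Chelation-controlled demethylation with MgI2·OEt2 (toluene/THF, 50 °C), which acts only on the ether ortho to the carbonyl, then gives 16.

**Further compounds**
F1 | step 8 | (2R,3S)-5-(benzyloxy)-2-[3-(benzyloxy)-4,5-dimethoxyphenyl]-4,6-dimethoxy-3-[(triethylsilyl)oxy]-2,3-dihydrobenzofuran-3-carbaldehyde | O=C[C@]1(O[Si](CC)(CC)CC)c2c(OC)c(OCc3ccccc3)c(OC)cc2O[C@@H]1c1cc(OCc2ccccc2)c(OC)c(OC)c1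
F2 | step 8 | (2R,3R)-6-(benzyloxy)-2-[3-(benzyloxy)-4,5-dimethoxyphenyl]-5,7-dimethoxy-3-[(triethylsilyl)oxy]chroman-4-one | COc1cc2c(c(OC)c1OCc1ccccc1)C(=O)[C@H](O[Si](CC)(CC)CC)[C@@H](c1cc(OCc3ccccc3)c(OC)c(OC)c1)O2
F3 | step 6 | (Z)-2-[3-(benzyloxy)-6-hydroxy-2,4-dimethoxyphenyl]-3-[3-(benzyloxy)-4,5-dimethoxyphenyl]prop-2-en-1-ol | OC/C(=C\c1cc(OCc2ccccc2)c(OC)c(OC)c1)c1c(O)cc(OC)c(OCc2ccccc2)c1OC
F4 | step 6 | [(2R,3S)-2-[3-(benzyloxy)-6-hydroxy-2,4-dimethoxyphenyl]-3-[3-(benzyloxy)-4,5-dimethoxyphenyl]oxiran-2-yl]methanol | OC[C@@]1(c2c(O)cc(OC)c(OCc3ccccc3)c2OC)O[C@H]1c1cc(OCc2ccccc2)c(OC)c(OC)c1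
F5 | step 6 | (2R,3R)-5-(benzyloxy)-2-[3-(benzyloxy)-4,5-dimethoxyphenyl]-3-(hydroxymethyl)-4,6-dimethoxy-2,3-dihydrobenzofuran-3-ol | OC[C@]1(O)c2c(OC)c(OCc3ccccc3)c(OC)cc2O[C@@H]1c1cc(OCc2ccccc2)c(OC)c(OC)c1
F6 | step 10 | (2R,3R)-6-hydroxy-2-(3-hydroxy-4,5-dimethoxyphenyl)-3,5,7-trimethoxychroman-4-one | COc1cc2c(c(OC)c1O)C(=O)[C@H](OC)[C@@H](c1cc(O)c(OC)c(OC)c1)O2
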